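**Retrosynthetic overview**
- The target (26) is traced back to the 8,9-alkene 25 (epoxide delivered last from the C10 hydroxyl), then to the C6 angelate 24, the 4,6-anti diol 21 and the trans-fused 4-hydroxy-6-ketone 20.
- The strategy rests on the seven-membered ring C1–C10–C9=C8(C14)–C7–C6–C5: with C8=C9 and the enol C5=C6 of the ketone it is a cyclohepta-1,4-diene whose C10 carbinol sits beside quaternary C1. It is cut at C1–C10 and C7–C8 into a vinylcarbenoid (C8–C9=C10–O, from diazo ester 13) and a 2-siloxydiene (C7=C6–C5=C1, compound 10).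
- Diene 10 carries C1–C6 with the C1 methyl and the C4 isopropyl carbinol, the ten carbons of (S)-terpinen-4-ol (1): ozonolysis and aldol reclosure contract the ring to a cyclopentene, then C7 is added.
- Ring order: cyclopentene, then a transient cyclopropane, then the seven-membered ring by Cope rearrangement, then the epoxide.

Key step: step 9

Remark: daucane numbering is used (C1 quaternary methyl carbon, C4 isopropyl carbinol, C5 ring-fusion CH, C6 acyloxy carbon, C8/C9 epoxide, C10 carbinol, C14 the methyl on C8); β is the face of the C4 isopropyl, the C5 hydrogen and the oxygens on C6, C8/C9 and C10, α the face of the C1 methyl and the C4 hydroxyl.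
Assumption: 1 is taken at high enantiomeric purity. Rh2(S-DOSP)4 is dirhodium tetrakis[(S)-N-(4-dodecylphenylsulfonyl)prolinate], a chiral carboxylate of divalent rhodium. Its antipode is assigned from the usual facial model of this catalyst family and is to be confirmed on the first run, the wrong-face product being a diastereomer because of C4.

Step 1
Reactants: 1 (S)-(+)-terpinen-4-ol
Product: 2 (S)-terpinen-4-yl triethylsilyl ether
Conditions: TESOTf, 2,6-lutidine, CH2Cl2, −78 to 0 °C
Reagents that add atoms: triethylsilyl trifluoromethanesulfonate, CC[Si](CC)(CC)OS(=O)(=O)C(F)(F)F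
Why: A silyl triflate with a hindered pyridine base silylates the tertiary alcohol (standard O-silylation); the ether later blocks retro-aldol cleavage at this carbinol and no stereocentre is touched.

Step 2
Reactants: 2 (S)-terpinen-4-yl triethylsilyl ether
Product: 4 keto aldehyde 3-isopropyl-6-oxo-3-(triethylsilyloxy)heptanal, via ozonide 3 (not isolated)
Conditions: O3, CH2Cl2, −78 °C; then PPh3, −78 °C to rt
Reagents that add atoms: ozone, [O-][O+]=O
Why: Ozonolysis of the only alkene with reductive work-up should open the six-membered ring to the 1,6-keto aldehyde, the silyl ether and the quaternary carbinol centre being inert.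

Step 3
Reactants: 4 keto aldehyde 3-isopropyl-6-oxo-3-(triethylsilyloxy)heptanal
Product: 6 enal 5-isopropyl-2-methyl-5-(triethylsilyloxy)cyclopent-1-ene-1-carbaldehyde, via aldol adduct 5 (not isolated)
Conditions: piperidine, AcOH (cat.), toluene, 60 °C
Reagents that add atoms: none
Why: The aldehyde enamine adds to the methyl ketone in a 5-(enolexo)-exo-trig intramolecular aldol addition and dehydration gives the conjugated cyclopentene carbaldehyde (aldol condensation with the regiochemistry known for cleaved p-menthenes); the near-neutral amine salt should limit β-elimination of the silyloxy group.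

Step 4
Reactants: 6 enal 5-isopropyl-2-methyl-5-(triethylsilyloxy)cyclopent-1-ene-1-carbaldehyde
Product: 7 allylic alcohol 1-[5-isopropyl-2-methyl-5-(triethylsilyloxy)cyclopent-1-en-1-yl]ethanol (both carbinol epimers)
Conditions: MeMgBr, THF, −78 to 0 °C
Reagents that add atoms: methylmagnesium bromide, C[Mg]Br
Why: Grignard 1,2-addition to the β,β-disubstituted enal brings in C7; the carbinol configuration is irrelevant because the next step oxidises it.

Step 5
Reactants: 7 allylic alcohol 1-[5-isopropyl-2-methyl-5-(triethylsilyloxy)cyclopent-1-en-1-yl]ethanol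
Product: 8 enone 1-acetyl-5-isopropyl-2-methyl-5-(triethylsilyloxy)cyclopent-1-ene
Conditions: Dess–Martin periodinane, NaHCO3, CH2Cl2, 0 °C to rt
Reagents that add atoms: none
Why: Buffered Dess–Martin oxidation converts the secondary allylic alcohol to the methyl ketone without acid that could ionise the tertiary silyloxy group.

Step 6
Reactants: 8 enone 1-acetyl-5-isopropyl-2-methyl-5-(triethylsilyloxy)cyclopent-1-ene
Product: 10 siloxydiene 1-[1-(tert-butyldimethylsilyloxy)ethenyl]-5-isopropyl-2-methyl-5-(triethylsilyloxy)cyclopent-1-ene, via lithium enolate 9 (not isolated)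
Conditions: LiN(iPr)2, THF, −78 °C; then TBSCl, HMPA, −78 °C to rt
Reagents that add atoms: tert-butyldimethylsilyl chloride, CC(C)(C)[Si](C)(C)Cl
Why: Kinetic deprotonation of the enone occurs at the acetyl methyl (α′) and not at the γ positions, and O-silylation of this cross-conjugated enolate gives the 2-siloxydiene C7=C6(OTBS)–C5=C1.

Step 7
Reactants: 11 methyl 4-oxobutanoate
Product: 12 methyl (E)-4-(triisopropylsilyloxy)but-3-enoate
Conditions: TIPSOTf, Et3N, CH2Cl2, 0 °C to rt; E isomer separated on Et3N-deactivated silica
Reagents that add atoms: triisopropylsilyl trifluoromethanesulfonate, CC(C)[Si](C(C)C)(C(C)C)OS(=O)(=O)C(F)(F)F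
Why: Soft enolisation with silyl triflate and amine silylates the aldehyde, not the ester, but does not control the geometry, so the E isomer (needed later to place the C10 oxygen trans to the C1 methyl) is isolated by chromatography, which the bulky silyl enol ether should tolerate.

Step 8
Reactants: 12 methyl (E)-4-(triisopropylsilyloxy)but-3-enoate
Product: 13 methyl (E)-2-diazo-4-(triisopropylsilyloxy)but-3-enoate
Conditions: p-ABSA, DBU, MeCN, 0 °C; used cold and promptly
Reagents that add atoms: 4-acetamidobenzenesulfonyl azide, CC(=O)Nc1ccc(cc1)S(=O)(=O)N=[N+]=[N-]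
Why: Regitz diazo transfer to the CH2 activated by both the ester and the vinyl group is the standard entry to vinyldiazoacetates from but-3-enoates and should leave the E enol ether intact.

Step 9
Reactants: 10 siloxydiene 1-[1-(tert-butyldimethylsilyloxy)ethenyl]-5-isopropyl-2-methyl-5-(triethylsilyloxy)cyclopent-1-ene; 13 methyl (E)-2-diazo-4-(triisopropylsilyloxy)but-3-enoate
Product: 15 hydroazulene 1,4-diene ester (C1 quaternary with α-methyl; C10 β-OTIPS; C8 methyl ester on C8=C9; C5=C6 TBS enol ether; C4 OTES), via cis-divinylcyclopropane 14 (not isolated)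
Conditions: Rh2(S-DOSP)4 (1 mol %), 2,2-dimethylbutane, −40 °C to rt, slow addition of 13; then toluene, 90 °C
Reagents that add atoms: none
Why: The chiral carboxylate of divalent rhodium turns 13 into a donor/acceptor vinylcarbenoid whose carbenoid carbon C8 adds to the electron-rich terminal C7=C6 silyl enol ether of 10 (the C5=C1 alkene is tetrasubstituted and shielded) in a concerted, asynchronous [2+1] closure that forms C8–C7 and C8–C6 and the three-membered ring of 14; this is the tandem cyclopropanation/divinylcyclopropane Cope rearrangement (formal (4+3) annulation) of vinyldiazoacetates with dienes, known with oxygenated dienes and with quaternary-carbon formation, although a 4-siloxy carbenoid together with this fully substituted diene terminus has not been tested. On warming, 14 should undergo the [3,3]-sigmatropic shift through the boat transition state, breaking the donor/acceptor-weakened C6–C8 bond and forming C1–C10, which closes the seven-membered ring as the 1,4-diene (C8=C9 and the C5=C6 silyl enol ether). The cyclopropane centres C6 and C8 are set by the catalyst (absolute face of C7=C6 and the cis placement of cyclopentenyl and siloxyvinyl groups), and the stereospecific boat relays them to C1 and C10: the E enol ether keeps the C10 silyloxy group outside while the C1 methyl is forced inside, so C10–O ends trans to the C1 methyl. The step needs reaction at C7=C6 only, attack at the carbenoid carbon and not at the vinylogous carbon (favoured by the E substituent and the hydrocarbon solvent), the cis-divinyl arrangement and one alkene face; catalyst control is relied on for the face because C4, the only resident centre, is remote from C7=C6 and its own bias is expected to turn C10 away from the isopropyl face. Heating to about 90 °C is intended because the inward methyl raises the barrier of the Cope step.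

Step 10
Reactants: 15 hydroazulene 1,4-diene ester
Product: 16 C14 allylic alcohol (CH2OH on C8)
Conditions: iBu2AlH, CH2Cl2, −78 °C
Reagents that add atoms: none
Why: 1,2-Reduction of the enoate by the aluminium hydride at low temperature should give the primary allylic alcohol, with the three silyl groups and the enol ether inert.

Step 11
Reactants: 16 C14 allylic alcohol
Product: 17 C14 allylic methanesulfonate (used crude)
Conditions: Ms2O, Et3N, CH2Cl2, −20 °C
Reagents that add atoms: methanesulfonic anhydride, CS(=O)(=O)OS(C)(=O)=O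
Why: Sulfonylation of the primary allylic hydroxyl with the anhydride gives one activated species, since no chloride is present to give an allylic chloride.

Step 12
Reactants: 17 C14 allylic methanesulfonate
Product: 18 C14-methyl diene (C8 methyl on C8=C9, C5=C6 TBS enol ether, C4 OTES, C10 OTIPS)
Conditions: LiEt3BH, THF, −78 to 0 °C
Reagents that add atoms: none
Why: The trialkylborohydride should displace the primary allylic sulfonate by direct SN2 hydride delivery (reductive deoxygenation), the SN2′ path being disfavoured at C9 next to the silyloxy-bearing neopentyl C10.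

Step 13
Reactants: 18 C14-methyl diene
Product: 20 trans-fused 4-hydroxy-6-ketone (C5–H β, C10 OTIPS kept), via 4-O-triethylsilyl ketone 19 (not isolated)
Conditions: HF·pyridine, pyridine, THF, 0 °C to rt
Reagents that add atoms: none
Why: Graded silyl lability lets buffered HF cleave the silyl enol ether and then the tertiary TES ether while the hindered secondary TIPS ether stays; C5 is set on ketonisation and acid-mediated enol equilibration, expected to favour the trans-fused ketone with C6 anti to the C4 isopropyl group, and the weakly acidic medium should avoid retro-aldol cleavage and migration of C8=C9 into conjugation.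

Step 14
Reactants: 20 trans-fused 4-hydroxy-6-ketone
Product: 21 4,6-anti diol (C6–OH β, C10 OTIPS)
Conditions: Me4NBH(OAc)3, MeCN/AcOH, −30 to −20 °C
Reagents that add atoms: none
Why: In this Evans–Saksena reduction the C4 hydroxyl exchanges onto boron and delivers hydride intramolecularly to the α face of the C6 carbonyl, so the new hydroxyl should be β (1,3-anti diol), and the mild acidic medium leaves the β,γ-alkene in place.

Step 15
Reactants: 21 4,6-anti diol; 22 angelic acid
Product: 24 C6 angelate (C10 OTIPS, C4–OH free), via mixed anhydride 23 (not isolated)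
Conditions: 22, 2,4,6-trichlorobenzoyl chloride, Et3N, toluene, rt; then 21, toluene, 80 °C
Reagents that add atoms: none
Why: Yamaguchi-type acylation through the hindered mixed anhydride esterifies the secondary C6 hydroxyl (the tertiary C4 hydroxyl is inert), and leaving out a nucleophilic catalyst avoids the addition–elimination that would turn the Z ester into the tiglate.

Step 16
Reactants: 24 C6 angelate
Product: 25 C10 allylic alcohol
Conditions: TBAF, AcOH, THF, rt to 45 °C
Reagents that add atoms: none
Why: Fluoride cleaves the remaining silyl ether, and the acetic acid buffer keeps the medium non-basic so that the angelate is neither cleaved nor migrated.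

Step 17
Reactants: 25 C10 allylic alcohol
Product: 26 target
Conditions: VO(acac)2 (5 mol %), tBuOOH, CH2Cl2, 0 °C to rt
Reagents that add atoms: tert-butyl hydroperoxide, CC(C)(C)OO
Why: In the hydroxyl-directed vanadium epoxidation the vanadate ester of the C10 hydroxyl delivers oxygen to the same (β) face of C8=C9, as is general for cyclohept-2-enols, while the electron-poor angelate alkene has no directing hydroxyl and should stay untouched.

**Compound list**
1 | (S)-(+)-terpinen-4-ol | CC1=CC[C@](O)(C(C)C)CC1 | starting material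
2 | (S)-terpinen-4-yl triethylsilyl ether | CC1=CC[C@](O[Si](CC)(CC)CC)(C(C)C)CC1 | intermediate
3 | ozonide (1,2,4-trioxolane) of 2, mixture at the two acetal carbons, not isolated | CC12OC(OO1)C[C@](O[Si](CC)(CC)CC)(C(C)C)CC2 | intermediate
4 | 3-isopropyl-6-oxo-3-(triethylsilyloxy)heptanal, C3 as in 1 | O=CC[C@](O[Si](CC)(CC)CC)(C(C)C)CCC(C)=O | intermediate
5 | aldol adduct 2-hydroxy-5-isopropyl-2-methyl-5-(triethylsilyloxy)cyclopentane-1-carbaldehyde, mixture at C1 and C2, not isolated | O=CC1C(C)(O)CC[C@@]1(O[Si](CC)(CC)CC)C(C)C | intermediate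
6 | 5-isopropyl-2-methyl-5-(triethylsilyloxy)cyclopent-1-ene-1-carbaldehyde | O=CC1=C(C)CC[C@@]1(O[Si](CC)(CC)CC)C(C)C | intermediate
7 | 1-[5-isopropyl-2-methyl-5-(triethylsilyloxy)cyclopent-1-en-1-yl]ethanol, carbinol epimers | CC(O)C1=C(C)CC[C@@]1(O[Si](CC)(CC)CC)C(C)C | intermediate
8 | 1-acetyl-5-isopropyl-2-methyl-5-(triethylsilyloxy)cyclopent-1-ene | CC(=O)C1=C(C)CC[C@@]1(O[Si](CC)(CC)CC)C(C)C | intermediate
9 | lithium enolate of 8 at the acetyl methyl, not isolated | [Li]OC(=C)C1=C(C)CC[C@@]1(O[Si](CC)(CC)CC)C(C)C | intermediate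
10 | 1-[1-(tert-butyldimethylsilyloxy)ethenyl]-5-isopropyl-2-methyl-5-(triethylsilyloxy)cyclopent-1-ene (2-siloxydiene C7=C6–C5=C1) | C=C(O[Si](C)(C)C(C)(C)C)C1=C(C)CC[C@@]1(O[Si](CC)(CC)CC)C(C)C | intermediate
11 | methyl 4-oxobutanoate | COC(=O)CCC=O | starting material
12 | methyl (E)-4-(triisopropylsilyloxy)but-3-enoate | COC(=O)C/C=C/O[Si](C(C)C)(C(C)C)C(C)C | intermediate
13 | methyl (E)-2-diazo-4-(triisopropylsilyloxy)but-3-enoate | COC(=O)C(=[N+]=[N-])/C=C/O[Si](C(C)C)(C(C)C)C(C)C | intermediate
14 | cis-divinylcyclopropane (C6, C7, C8): C6 carries OTBS and the cyclopentenyl group, C8 the methyl ester and the (E)-2-(TIPSO)ethenyl group, cyclopentenyl cis to siloxyvinyl; not isolated | CC(C)(C)[Si](C)(C)O[C@@]1(C2=C(C)CC[C@@]2(O[Si](CC)(CC)CC)C(C)C)C[C@]1(C(=O)OC)/C=C/O[Si](C(C)C)(C(C)C)C(C)C | intermediate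
15 | hydroazulene 1,4-diene ester: C1 quaternary (α-methyl), C4 OTES, C5=C6 TBS enol ether, C8 CO2Me on C8=C9, C10 β-OTIPS | CC(C)(C)[Si](C)(C)OC1=C2[C@](O[Si](CC)(CC)CC)(C(C)C)CC[C@]2(C)[C@H](O[Si](C(C)C)(C(C)C)C(C)C)C=C(C(=O)OC)C1 | intermediate
16 | C14 allylic alcohol of 15 (CH2OH on C8) | CC(C)(C)[Si](C)(C)OC1=C2[C@](O[Si](CC)(CC)CC)(C(C)C)CC[C@]2(C)[C@H](O[Si](C(C)C)(C(C)C)C(C)C)C=C(CO)C1 | intermediate
17 | C14 allylic methanesulfonate | CC(C)(C)[Si](C)(C)OC1=C2[C@](O[Si](CC)(CC)CC)(C(C)C)CC[C@]2(C)[C@H](O[Si](C(C)C)(C(C)C)C(C)C)C=C(COS(C)(=O)=O)C1 | intermediate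
18 | C14-methyl diene (C8 methyl, C5=C6 TBS enol ether, C4 OTES, C10 OTIPS) | CC(C)(C)[Si](C)(C)OC1=C2[C@](O[Si](CC)(CC)CC)(C(C)C)CC[C@]2(C)[C@H](O[Si](C(C)C)(C(C)C)C(C)C)C=C(C)C1 | intermediate
19 | 4-O-triethylsilyl 6-ketone, C10 OTIPS, C5 not yet fixed; not isolated | O=C1CC(C)=C[C@@H](O[Si](C(C)C)(C(C)C)C(C)C)[C@@]2(C)CC[C@@](O[Si](CC)(CC)CC)(C(C)C)C12 | intermediate
20 | trans-fused 4-hydroxy-6-ketone, C5–H β, C10 OTIPS | O=C1CC(C)=C[C@@H](O[Si](C(C)C)(C(C)C)C(C)C)[C@@]2(C)CC[C@@](O)(C(C)C)[C@H]12 | intermediate
21 | 4,6-anti diol (4α-OH, 6β-OH), C10 OTIPS | O[C@H]1CC(C)=C[C@@H](O[Si](C(C)C)(C(C)C)C(C)C)[C@@]2(C)CC[C@@](O)(C(C)C)[C@H]12 | intermediate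
22 | angelic acid, (Z)-2-methylbut-2-enoic acid | C/C=C(/C)C(=O)O | starting material
23 | angelic 2,4,6-trichlorobenzoic mixed anhydride, not isolated | C/C=C(/C)C(=O)OC(=O)c1c(Cl)cc(Cl)cc1Cl | intermediate
24 | C6 angelate, C10 OTIPS, C4–OH free | C/C=C(/C)C(=O)O[C@H]1CC(C)=C[C@@H](O[Si](C(C)C)(C(C)C)C(C)C)[C@@]2(C)CC[C@@](O)(C(C)C)[C@H]12 | intermediate
25 | C10 allylic alcohol, C6 angelate | C/C=C(/C)C(=O)O[C@H]1CC(C)=C[C@@H](O)[C@@]2(C)CC[C@@](O)(C(C)C)[C@H]12 | intermediate
26 | target | C/C=C(/C)C(=O)O[C@H]1C[C@@]2(C)O[C@H]2[C@@H](O)[C@@]2(C)CC[C@@](O)(C(C)C)[C@H]12 | target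

Total step count: 17.
Longest linear sequence: 15 steps (steps 1–6, then 9–17).

**Steps most likely to fail**

Step 9. The carbenoid may add to the 1,1-disubstituted silyl enol ether with the cyclopentenyl group trans to the siloxyvinyl group. The hindered boat Cope (methyl inside) may also be outrun by heterolytic opening of the siloxy/ester cyclopropane, or the enol ether may attack the oxygen-bearing vinylogous terminus of the carbenoid. The fallback moves the C6 oxygen out of the annulation and sets out from enal 6. Wittig methylenation (Ph3PCH3Br, KOtBu, THF) should give the vinyl diene F1. F1 and 13 under the same Rh2(S-DOSP)4 conditions present a monosubstituted vinyl group on a 2-methylcycloalkene, the diene type for which cyclopropanation cis to the carbenoid vinyl and quaternary-centre-forming Cope rearrangement are documented. Through the divinylcyclopropane F2 this should give the diene ester F3. Hydroboration–oxidation (BH3·SMe2; NaBO3·4H2O) of the electron-rich C5=C6 bond beside the deactivated enoate should give the C6 alcohol F4 (either face is acceptable). iBu2AlH then gives the diol F5, selective sulfonylation of the primary allylic hydroxyl (Ms2O, 2,4,6-collidine, −40 °C) the mesylate F6, and LiEt3BH the C14-methyl alcohol F7. Dess–Martin oxidation of F7 gives ketone 19, where the route is rejoined; the conditions of step 13 turn 19 into 20 and level C5.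

Step 13. Ketonisation may deliver the C5 proton from the α face (cis-fused ketone) without later convergence on the trans isomer. The unmasked β-hydroxy ketone may also undergo retro-aldol cleavage, dehydration or shift of C8=C9 into conjugation. The fallback makes no enolisable ketone and sets out from 18. CsF and PhNTf2 (DME, rt) should convert the silyl enol ether into the enol triflate F8. Reduction with Pd(OAc)2, PPh3, HCO2H and Bu3N (DMF, 60 °C; zerovalent palladium formed in the flask) should give the 5,6-alkene F9. Hydroboration–oxidation (BH3·SMe2; NaBO3·4H2O) adds H at C5 and OH at C6 in one syn event to give the 6β-alcohol F10. Attack is expected from the β face, since the α face carries both the C1 methyl and the C4 silyloxy group, and at C5=C6 rather than C8=C9, where boron would sit beside the silyloxy-bearing C10; neither selectivity is assured. HF·pyridine then removes the TES group and gives diol 21, where the route is rejoined.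

Step 15. Acylation of the hindered C6 hydroxyl may be slow, and long heating may isomerise the angelate to the E (tiglate) ester. The fallback builds the Z alkene on the ester and sets out from 21. Steglich esterification with 2-[bis(2,2,2-trifluoroethoxy)phosphoryl]propanoic acid (DCC, DMAP, CH2Cl2) should give the phosphonate ester F11. Still–Gennari olefination (KN(SiMe3)2, 18-crown-6, THF, −78 °C; acetaldehyde) should then give the Z ester 24, where the route is rejoined.

Further compounds
F1 | step 9 | 1-ethenyl-5-isopropyl-2-methyl-5-(triethylsilyloxy)cyclopent-1-ene | C=CC1=C(C)CC[C@@]1(O[Si](CC)(CC)CC)C(C)C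
F2 | step 9 | cis-divinylcyclopropane from F1 and 13 (C6–H, cyclopentenyl cis to siloxyvinyl) | [C@@H]1(C2=C(C)CC[C@@]2(O[Si](CC)(CC)CC)C(C)C)C[C@]1(C(=O)OC)/C=C/O[Si](C(C)C)(C(C)C)C(C)C
F3 | step 9 | hydroazulene 5,6-ene/8,9-ene methyl ester (C6–H, C4 OTES, C10 OTIPS) | C1=C2[C@](O[Si](CC)(CC)CC)(C(C)C)CC[C@]2(C)[C@H](O[Si](C(C)C)(C(C)C)C(C)C)C=C(C(=O)OC)C1
F4 | step 9 | C6 alcohol of the 8,9-ene ester (C5 and C6 not fixed) | OC1CC(C(=O)OC)=C[C@@H](O[Si](C(C)C)(C(C)C)C(C)C)[C@@]2(C)CC[C@@](O[Si](CC)(CC)CC)(C(C)C)C12
F5 | step 9 | C6,C14 diol (C5 and C6 not fixed) | OC1CC(CO)=C[C@@H](O[Si](C(C)C)(C(C)C)C(C)C)[C@@]2(C)CC[C@@](O[Si](CC)(CC)CC)(C(C)C)C12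
F6 | step 9 | C14 methanesulfonate of F5 | OC1CC(COS(C)(=O)=O)=C[C@@H](O[Si](C(C)C)(C(C)C)C(C)C)[C@@]2(C)CC[C@@](O[Si](CC)(CC)CC)(C(C)C)C12
F7 | step 9 | C14-methyl C6 alcohol (C4 OTES, C10 OTIPS; C5 and C6 not fixed) | OC1CC(C)=C[C@@H](O[Si](C(C)C)(C(C)C)C(C)C)[C@@]2(C)CC[C@@](O[Si](CC)(CC)CC)(C(C)C)C12
F8 | step 13 | C6 enol trifluoromethanesulfonate of the C14-methyl diene | O=S(=O)(OC1=C2[C@](O[Si](CC)(CC)CC)(C(C)C)CC[C@]2(C)[C@H](O[Si](C(C)C)(C(C)C)C(C)C)C=C(C)C1)C(F)(F)F
F9 | step 13 | C14-methyl 5,6-ene/8,9-ene (C6–H, C4 OTES, C10 OTIPS) | C1=C2[C@](O[Si](CC)(CC)CC)(C(C)C)CC[C@]2(C)[C@H](O[Si](C(C)C)(C(C)C)C(C)C)C=C(C)C1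
F10 | step 13 | 6β-alcohol with C5–H β, C4 OTES, C10 OTIPS | O[C@H]1CC(C)=C[C@@H](O[Si](C(C)C)(C(C)C)C(C)C)[C@@]2(C)CC[C@@](O[Si](CC)(CC)CC)(C(C)C)[C@H]12
F11 | step 15 | C6 2-[bis(2,2,2-trifluoroethoxy)phosphoryl]propanoate of 21 | CC(C(=O)O[C@H]1CC(C)=C[C@@H](O[Si](C(C)C)(C(C)C)C(C)C)[C@@]2(C)CC[C@@](O)(C(C)C)[C@H]12)P(=O)(OCC(F)(F)F)OCC(F)(F)F
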